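**Retrosynthetic overview**
1. C7 carbinol: chelation-controlled hydride reduction of the (S)-α-aryloxy aryl ketone, so that C8 (S) sets C7 (R).
2. C7–aryl bond: 3,4-dimethoxyphenyl Grignard reagent (from catechol) added to a Weinreb amide.
3. Cinnamyl alcohol arm: Suzuki coupling of (E)-3-iodoallyl alcohol (from propargyl alcohol) with an aryl boronate made by sterically governed Ir C–H borylation para to the ether oxygen.
4. Key 8–O–4' bond: Cu-catalysed, stereoretentive O-arylation of the (S)-lactic Weinreb amide with 2-iodo-1,3-dimethoxybenzene (from resorcinol). C8 comes from the lactate pool.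
5. No ring is formed. Both benzene rings are bought as benzenediols and only decorated.

Assumption: the SMILES is read as the (1R,2S) [7R,8S, erythro], (E) isomer. Neolignan numbering (C7 carbinol, C8 ether carbon, C9 methyl) is used in the comments.

**Route**

Step 1
Reactants: 1 resorcinol (benzene-1,3-diol)
Product: 2 1,3-dimethoxybenzene
Conditions: MeI (2.5 equiv), K2CO3 (3 equiv), acetone, reflux, 12 h
Reagents that add atoms: iodomethane, CI
Why: Williamson ether synthesis, in which the carbonate-generated phenoxides are O-methylated by SN2 on MeI; no stereocentre is involved.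

Step 2
Reactants: 2 1,3-dimethoxybenzene
Product: 4 2-iodo-1,3-dimethoxybenzene, via 2,6-dimethoxyphenyllithium 3 (not isolated)
Conditions: n-BuLi (1.1 equiv), THF, 0 °C to rt, 2 h; then I2 (1.15 equiv), THF, −78 °C to rt
Reagents that add atoms: iodine, [I][I]
Why: Directed ortho metalation, in which the two methoxy groups cooperatively acidify and coordinate at C2, so lithiation and iodine quench occur only between them.

Step 3
Reactants: 5 methyl (S)-lactate
Product: 6 (S)-2-hydroxy-N-methoxy-N-methylpropanamide
Conditions: MeNHOMe·HCl (2.5 equiv), i-PrMgCl (5.0 equiv), THF, −20 to 0 °C; sat. aq NH4Cl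
Reagents that add atoms: N,O-dimethylhydroxylamine hydrochloride, CNOC.Cl
Why: Weinreb amidation (acyl substitution of the ester by the magnesium amide); the neighbouring magnesium alkoxide suppresses α-deprotonation, so the (S) centre is carried over unchanged.

Step 4
Reactants: 4 2-iodo-1,3-dimethoxybenzene; 6 (S)-2-hydroxy-N-methoxy-N-methylpropanamide (1.5 equiv)
Product: 7 (S)-2-(2,6-dimethoxyphenoxy)-N-methoxy-N-methylpropanamide
Conditions: CuI (10 mol %), 3,4,7,8-tetramethyl-1,10-phenanthroline (Me4Phen, 20 mol %), Cs2CO3 (2 equiv), 4 Å MS, toluene, 90 °C, 24 h, Ar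
Reagents that add atoms: none
Why: Proposed new method: a stereoretentive, substrate-chelation-assisted Ullmann-type C(aryl)–O coupling of an enantiopure α-hydroxy Weinreb amide with a doubly ortho-substituted, electron-rich aryl iodide, a pairing not yet described, in which Cs2CO3 turns 6 into its alkoxide, the alkoxide binds (Me4Phen)Cu as an O,O-chelate through alkoxide and amide carbonyl, an ortho-OMe of 4 pre-coordinates monovalent copper and guides oxidative addition into the carbon–iodine bond, and the crowded trivalent aryl copper alkoxide collapses quickly by C–O reductive elimination, so only the O–H bond of 6 is broken, C8 keeps its (S) configuration and the weak heterogeneous base leaves the α-C–H alone; the closest known reaction type is the CuI/phenanthroline-catalysed Ullmann etherification of simple aryl iodides with secondary alcohols, which runs with retention at the carbinol carbon.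

Step 5
Reactants: 7 (S)-2-(2,6-dimethoxyphenoxy)-N-methoxy-N-methylpropanamide
Product: 8 (S)-2-[2,6-dimethoxy-4-(4,4,5,5-tetramethyl-1,3,2-dioxaborolan-2-yl)phenoxy]-N-methoxy-N-methylpropanamide
Conditions: [Ir(OMe)(cod)]2 (1.5 mol %), 4,4'-di-tert-butyl-2,2'-bipyridine (3 mol %), B2pin2 (1.0 equiv), MTBE, 80 °C (sealed), 16 h
Reagents that add atoms: bis(pinacolato)diboron, CC1(C)OB(OC1(C)C)B1OC(C)(C)C(C)(C)O1
Why: Iridium-catalysed aromatic C–H borylation (C–H activation by a trisboryl iridium complex) is governed by sterics, and in 7 only the C–H para to the ether oxygen has no ortho substituent, so boron enters there alone, a position electrophilic substitution cannot reach, while the amide and C8 are untouched under neutral conditions.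

Step 6
Reactants: 9 propargyl alcohol (prop-2-yn-1-ol)
Product: 10 (E)-3-(tributylstannyl)prop-2-en-1-ol
Conditions: Bu3SnH (1.3 equiv), AIBN (3 mol %), neat, 80 °C, 2 h; chromatography
Reagents that add atoms: tributyltin hydride, CCCC[SnH](CCCC)CCCC
Why: Radical hydrostannation of a terminal alkyne, in which reversible stannyl radical addition equilibrates the adducts to the terminal (E)-vinylstannane as the major, separable isomer.

Step 7
Reactants: 10 (E)-3-(tributylstannyl)prop-2-en-1-ol
Product: 11 (E)-3-iodoprop-2-en-1-ol
Conditions: I2 (1.05 equiv), CH2Cl2, 0 °C, 30 min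
Reagents that add atoms: iodine, [I][I]
Why: Iododestannylation (electrophilic ipso substitution at the vinyl carbon–tin bond) proceeds with retention of the (E) geometry.

Step 8
Reactants: 8 (S)-2-[2,6-dimethoxy-4-(4,4,5,5-tetramethyl-1,3,2-dioxaborolan-2-yl)phenoxy]-N-methoxy-N-methylpropanamide; 11 (E)-3-iodoprop-2-en-1-ol (1.2 equiv)
Product: 12 (S)-2-{4-[(E)-3-hydroxyprop-1-en-1-yl]-2,6-dimethoxyphenoxy}-N-methoxy-N-methylpropanamide
Conditions: Pd(dppf)Cl2 (5 mol %), K3PO4 (3 equiv), THF/H2O (9:1), 45 °C, 6 h
Reagents that add atoms: none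
Why: Suzuki–Miyaura coupling, in which zerovalent palladium inserts into the vinyl carbon–iodine bond with retention, the phosphate-activated boronate transmetalates and reductive elimination gives the (E)-cinnamyl alcohol arm, while the mild base leaves the Weinreb amide and C8 alone.

Step 9
Reactants: 13 catechol (benzene-1,2-diol)
Product: 14 1,2-dimethoxybenzene (veratrole)
Conditions: MeI (2.5 equiv), K2CO3 (3 equiv), acetone, reflux, 12 h
Reagents that add atoms: iodomethane, CI
Why: Williamson ether synthesis by double SN2 O-methylation of the catecholate; no stereocentre is involved.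

Step 10
Reactants: 14 1,2-dimethoxybenzene
Product: 15 4-bromo-1,2-dimethoxybenzene
Conditions: NBS (1.02 equiv), MeCN, 0 °C to rt, 2 h
Reagents that add atoms: N-bromosuccinimide, O=C1CCC(=O)N1Br
Why: Electrophilic aromatic bromination goes para to one methoxy group (position 4), the most activated and least hindered site of veratrole.

Step 11
Reactants: 15 4-bromo-1,2-dimethoxybenzene (2.5 equiv); 12 (S)-2-{4-[(E)-3-hydroxyprop-1-en-1-yl]-2,6-dimethoxyphenoxy}-N-methoxy-N-methylpropanamide
Product: 18 (S)-1-(3,4-dimethoxyphenyl)-2-{4-[(E)-3-hydroxyprop-1-en-1-yl]-2,6-dimethoxyphenoxy}propan-1-one, via 3,4-dimethoxyphenylmagnesium bromide 16 (not isolated), via bromomagnesium tetrahedral adduct 17 (not isolated)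
Conditions: 15, Mg turnings (2.8 equiv), THF, 40 °C, 1 h; then 12, THF, −20 to 0 °C, 1 h; sat. aq NH4Cl, 0 °C
Reagents that add atoms: none
Why: Grignard formation followed by the Weinreb ketone synthesis, in which the first equivalent of 16 deprotonates the allylic OH and the second adds to the amide to give the chelated adduct 17, which cannot collapse before the quench, so no over-addition occurs and the cold, nearly neutral work-up keeps C8 (S) from enolising.

Step 12
Reactants: 18 (S)-1-(3,4-dimethoxyphenyl)-2-{4-[(E)-3-hydroxyprop-1-en-1-yl]-2,6-dimethoxyphenoxy}propan-1-one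
Product: 19 (1R,2S)-1-(3,4-dimethoxyphenyl)-2-{4-[(E)-3-hydroxyprop-1-en-1-yl]-2,6-dimethoxyphenoxy}propan-1-ol (CNP0155793.1)
Conditions: Zn(BH4)2 (1.5 equiv, 0.15 M in Et2O), Et2O/CH2Cl2 (4:1), −40 °C, 2 h; then H2O; chromatography removes the minor threo isomer
Reagents that add atoms: none
Why: Cram-chelate-controlled hydride reduction, in which divalent zinc ties the carbonyl oxygen and the C8 aryloxy oxygen (supported by an ortho-OMe) into a five-membered chelate and hydride enters from the face carrying the C8–H rather than the C8–CH3, turning the (S)-ketone into the (1R,2S)-erythro alcohol, while alkene, aryl ethers and allylic alcohol are inert.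

**Compound list**
1 | resorcinol (benzene-1,3-diol) | Oc1cccc(O)c1 | starting material
2 | 1,3-dimethoxybenzene | COc1cccc(OC)c1 | intermediate
3 | 2,6-dimethoxyphenyllithium (not isolated) | [Li]c1c(OC)cccc1OC | intermediate
4 | 2-iodo-1,3-dimethoxybenzene | COc1cccc(OC)c1I | intermediate
5 | methyl (S)-lactate | COC(=O)[C@H](C)O | starting material
6 | (S)-2-hydroxy-N-methoxy-N-methylpropanamide | CON(C)C(=O)[C@H](C)O | intermediate
7 | (S)-2-(2,6-dimethoxyphenoxy)-N-methoxy-N-methylpropanamide | CON(C)C(=O)[C@H](C)Oc1c(OC)cccc1OC | intermediate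
8 | (S)-2-[2,6-dimethoxy-4-(4,4,5,5-tetramethyl-1,3,2-dioxaborolan-2-yl)phenoxy]-N-methoxy-N-methylpropanamide | CON(C)C(=O)[C@H](C)Oc1c(OC)cc(B2OC(C)(C)C(C)(C)O2)cc1OC | intermediate
9 | propargyl alcohol (prop-2-yn-1-ol) | C#CCO | starting material
10 | (E)-3-(tributylstannyl)prop-2-en-1-ol | CCCC[Sn](CCCC)(CCCC)/C=C/CO | intermediate
11 | (E)-3-iodoprop-2-en-1-ol | OC/C=C/I | intermediate
12 | (S)-2-{4-[(E)-3-hydroxyprop-1-en-1-yl]-2,6-dimethoxyphenoxy}-N-methoxy-N-methylpropanamide | CON(C)C(=O)[C@H](C)Oc1c(OC)cc(/C=C/CO)cc1OC | intermediate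
13 | catechol (benzene-1,2-diol) | Oc1ccccc1O | starting material
14 | 1,2-dimethoxybenzene (veratrole) | COc1ccccc1OC | intermediate
15 | 4-bromo-1,2-dimethoxybenzene | COc1ccc(Br)cc1OC | intermediate
16 | 3,4-dimethoxyphenylmagnesium bromide (not isolated) | COc1ccc([Mg]Br)cc1OC | intermediate
17 | bromomagnesium tetrahedral adduct: bis(bromomagnesium) salt of (2S)-1-(3,4-dimethoxyphenyl)-1-[methoxy(methyl)amino]-2-{4-[(E)-3-hydroxyprop-1-en-1-yl]-2,6-dimethoxyphenoxy}propan-1-ol (not isolated) | CON(C)C(O[Mg]Br)(c1ccc(OC)c(OC)c1)[C@H](C)Oc1c(OC)cc(/C=C/CO[Mg]Br)cc1OC | intermediate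
18 | (S)-1-(3,4-dimethoxyphenyl)-2-{4-[(E)-3-hydroxyprop-1-en-1-yl]-2,6-dimethoxyphenoxy}propan-1-one | COc1ccc(C(=O)[C@H](C)Oc2c(OC)cc(/C=C/CO)cc2OC)cc1OC | intermediate
19 | (1R,2S)-1-(3,4-dimethoxyphenyl)-2-{4-[(E)-3-hydroxyprop-1-en-1-yl]-2,6-dimethoxyphenoxy}propan-1-ol | COc1ccc([C@@H](O)[C@H](C)Oc2c(OC)cc(/C=C/CO)cc2OC)cc1OC | target

**Counts**
Total step count: 12.
Longest linear sequence: 7 steps (1, 2, 4, 5, 8, 11, 12). The side branches are step 3, steps 6–7 and steps 9–10.

**Three steps most likely to fail**

Step 4, the new coupling, may suffer from slow oxidative addition of the hindered iodide, hydrodeiodination or partial epimerisation.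
- The fallback uses known chemistry. It sets out from 2 and comes back at 7.
- Compound 2 is lithiated as in step 2 to 3, which is trapped with B(OMe)3 to give dimethyl (2,6-dimethoxyphenyl)boronate F1.
- Aqueous H2O2 oxidises this to 2,6-dimethoxyphenol F2.
- A Mitsunobu reaction (PPh3, DIAD, THF, 0 °C to rt) with purchased methyl (R)-lactate F3 goes with clean inversion to methyl (S)-2-(2,6-dimethoxyphenoxy)propanoate F4.
- MeNHOMe·HCl/i-PrMgCl as in step 3 converts that ester into 7.

Step 12 may give a poor erythro/threo ratio, because the aryl ether oxygen is a weak chelating donor.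
- The fallback sets out from 18 and comes back at 19.
- It gives up substrate (chelate) control for catalyst control: asymmetric transfer hydrogenation with RuCl(p-cymene)[(S,S)-TsDPEN] (1 mol %) in HCO2H/Et3N (5:2) at rt.
- The catalyst recognises the aryl group of the ketone and delivers hydride to the face that gives the (1R) carbinol, independent of chelation.
- No new compound arises (F0).

Step 8 may suffer from a sensitive free iodoallyl alcohol and from protodeboronation or sluggish transmetalation of the electron-rich boronate.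
- The fallback sets out from 8 and comes back at 12 by reversing the polarity of the partners.
- CuBr2 (3 equiv) in MeOH/H2O at 80 °C converts 8 into (S)-2-(4-bromo-2,6-dimethoxyphenoxy)-N-methoxy-N-methylpropanamide F5.
- A Stille coupling of this bromide with stannane 10 (Pd(PPh3)4, toluene, 100 °C) gives 12 directly and makes step 7 unnecessary.

**Further compounds**
F1 | step 4 | dimethyl (2,6-dimethoxyphenyl)boronate | COB(OC)c1c(OC)cccc1OC
F2 | step 4 | 2,6-dimethoxyphenol | COc1cccc(OC)c1O
F3 | step 4 | methyl (R)-lactate (purchased) | COC(=O)[C@@H](C)O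
F4 | step 4 | methyl (S)-2-(2,6-dimethoxyphenoxy)propanoate | COC(=O)[C@H](C)Oc1c(OC)cccc1OC
F0 | step 12 | none | none
F5 | step 8 | (S)-2-(4-bromo-2,6-dimethoxyphenoxy)-N-methoxy-N-methylpropanamide | CON(C)C(=O)[C@H](C)Oc1c(OC)cc(Br)cc1OC
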